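## Analysis of the target

Compound 33 is a single 14-membered macrolactone, numbered here C1 (lactone carbonyl) through C13 (the carbon bearing the ring oxygen), with the side chain continuing as C14–C24; C3 carries a carboxymethyl arm (C1′, C2′), C9 a methyl group, C11 a hydroxyl, and C15 the side-chain hydroxyl. The three stereocentres form a 1,3,5-triol array whose central oxygen is the lactone oxygen: C11 (S) and C13 (R) are 1,3-syn, C13 and C15 (S) are 1,3-anti. Three E alkenes sit in the ring (trisubstituted C2=C3, disubstituted C5=C6, trisubstituted C8=C9), so C4 and C7 are doubly allylic, C4 being also γ to the ester, and the triene can slide into conjugation under base or metal hydrides. The arm makes C1–C3–C1′–C2′ a 3-substituted glutaconic half-ester whose C1′ methylene is doubly activated, so the acid is best unveiled last. The hydroxyls at C11 and C15 flank the acylated C13 oxygen and can transacylate under base. The difficulty is to fix the geometry of the trisubstituted enoate inside a macrocycle while building a base-sensitive skipped diene and telling three similar oxygens apart. The feature used is that at C2=C3 the ring carbon C4 lies cis to the C1 carbonyl and the arm trans: C4 therefore occupies exactly the place of the single β-hydrogen of a plain (E)-enoate, the hydrogen a carbonyl-bound metal can reach.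

## Retrosynthetic reasoning

**33 back to 29 (no skeletal bond cut).** The acid and the two free hydroxyls are traced through 32, 31 and 30 to lactone 29, where the arm ends in a primary silyl ether and C11 and C15 carry secondary silyl ethers. Keeping the arm at the alcohol oxidation level leaves C1′ unactivated while the ring is made. The forward steps must free the primary oxygen selectively, oxidise it in two mild stages, and then remove the remaining silyl groups without base.

**29 back to 28 (cut C3–C4, with allylic transposition).** Cutting C3–C4 and moving C5=C6 back to a terminal C4=C5 alkene with a carbonate on C6 turns the trisubstituted enoate into a simple E-disubstituted enoate ester of the C13 oxygen. This bond is chosen because the β-hydrogen of that enoate is the only hydrogen a chelated metal can cleave, and it sits where C4 must go. One event then makes the C3–C4 bond, fixes the C2=C3 geometry, creates C5=C6 and closes the ring. A cut at the lactone C–O bond would leave the enoate geometry to an earlier step and would require activating an acid next to the skipped diene. A cut at C5=C6 would give no handle on either alkene geometry. The forward reaction has to achieve ester-directed C–H metalation, insertion of the tethered alkene across 14 atoms, and β-oxygen elimination giving the E alkene, all faster than oligomerisation.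

**28 back to 22 and 26 (cut the C13–O–C1 ester).** Acylation of the C13 alcohol 22 with acid 26 is the convergent junction. Acid 26 is cut at its C2=C3 alkene into silyl ether 24 and acrylic acid 25 (cross-metathesis), and 24 comes from but-3-en-1-ol 23.

**22 back to 18 (cut C5–C6).** The C6 carbonate of 22 and 21 derives from allylic alcohol 20, made by adding a vinyl nucleophile to aldehyde 19, itself the oxidation product of homoallylic alcohol 18. The C6 centre needs no control because the key step destroys it. Through these steps the C13 oxygen carries a triethylsilyl group so that it alone can be freed (21 to 22) beside the two tert-butyldimethylsilyl ethers.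

**18 back to 14 and 15 (cut C7–C8 and C9–CH3).** The E-trisubstituted C8=C9 alkene is traced to terminal alkyne 14: syn methyl–aluminium addition gives alane 16, and its ate complex 17 is alkylated by oxirane 15, which supplies C6 and C7. The syn addition fixes the alkene geometry by mechanism.

**14 back to 9 and 10 (cut C9–C10).** The homopropargylic C11 carbinol of 12 (then 13, 14) arises by opening epoxide 9 at its unsubstituted carbon with acetylide 11 from ethynyltrimethylsilane 10. The C11 configuration is untouched.

**9 back to 5 (C11–O bond from the alkene).** Epoxide 9 is the triethylsilyl ether of epoxy alcohol 8, which comes from cyclic iodocarbonate 7 and hence from carbonate 6 of homoallylic alcohol 5. The carbonate oxygen is delivered intramolecularly to C11, which sets the 1,3-syn relationship to C13 with substrate control.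

**5 back to 1 (cut C12–C13 and C14–C15).** Two reagent-controlled allylborations, separated by silylation (2 to 3) and ozonolysis (3 to 4), set C15 and then C13 (anti), starting from decanal 1.

## Alternatives that were turned down

**Alternative 1:** The disconnection is two aldol bonds, C12–C13 and C10–C11. In the forward step the aldolase DERA adds two molecules of acetaldehyde A2 in sequence to chloroacetaldehyde A1 and delivers the C9–C14 unit as (3R,5S)-6-chloro-3,5-dihydroxyhexanal A3, which rests as its six-membered lactol.
- For it: C11 and C13 are set syn with enzyme control from two-carbon feedstocks, in water, without protecting groups. The lactol also ties up the C13 oxygen and leaves the C11 hydroxyl free. On this point it is stronger than the chosen route, which spends steps 5–7 on C11 and a silyl group on and off at C13.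
- Against it: the step closes no ring of the target and touches none of the hard bonds. C9 arrives as an aldehyde that still has to become the E-trisubstituted C8=C9 alkene. C14 arrives as a primary chloride β to oxygen, a poor electrophile for joining the C15–C24 part, and C15 would need a separate anti-selective event. A macrocyclisation and the C2=C3 geometry remain entirely open.
- Comparison: the chosen strategy concentrates ring closure and both new alkene geometries in one late step; the enzyme route only improves a part that conventional chemistry already handles reliably.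

**Alternative 2:** The disconnection is the O13–C1 ester bond together with the C15–H bond. The precursor is the open-chain C1 enal/C15 ketone A4 with free C11 and C13 hydroxyls. With catalytic samarium diiodide A5 the C13 hydroxyl adds to the aldehyde and the hemiacetal hydrogen is passed to C15 (Evans–Tishchenko), giving lactone A6.
- For it: ring closure and the C15 stereocentre come in one redox-neutral step, the 1,3-anti outcome is the one required, and only the C13 hemiacetal can deliver hydride through a six-membered transition state, so C11 needs no protection. It creates a stereocentre where the chosen key step creates none.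
- Against it: the acyl donor is a β,β-disubstituted enal, a poor partner for hemiacetal formation, and doing this across 14 atoms is reversible and entropically costly. The β-hydroxy ketone can undergo retro-aldol or elimination at a Lewis-acidic samarium centre, and divalent samarium reduces enals. Above all, A4 must already contain the C2=C3 geometry, so the hardest element is pushed into a long linear sequence.
- Comparison: the chosen precursor 28 carries only a simple E-enoate made in one metathesis step, and the enoate geometry follows from the mechanism of ring closure.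

**Alternative 3:** The disconnection is C5–C6 as a triple bond. Diyne A7, with two methyl-capped alkynes, is closed by the molybdenum alkylidyne Mo(≡C–C6H4-4-OMe)(OSiPh3)3 A8 to cycloalkyne A9 with loss of but-2-yne A10; a trans-selective hydrometalation and protodemetalation would then give the E alkene.
- For it: alkyne metathesis is among the most dependable macrocyclisations, tolerates esters, silyl ethers and alkenes, and a 14-membered cycloalkyne is accessible. On reliability of the ring closure it is clearly stronger than the chosen step, which is untested.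
- Against it: two further steps are needed to reach the alkene, in the presence of three other alkenes. The C4 methylene of A7 and A9 is propargylic, allylic and γ to the ester, so allene formation threatens. A7 still needs the trisubstituted enoate built with defined geometry beforehand, plus two propargylic C–C bonds.
- Comparison: the chosen route replaces enoate construction, ring closure and alkyne reduction by one C–H allylation and offers step economy and mechanistic control of C2=C3, at the price of higher risk in that step.

Key step: step 20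

Remark on the chemistry: C6 of 20, 21, 22 and 28 is formed without control in step 14 and is destroyed in step 20; both epimers are carried together and the SMILES show one of them. The spatial arrangement at C11, C13 and C15 is that of 33 in every intermediate, even where the CIP letter changes with the substituents.

## Route

Step 1
Reactants: 1 decanal
Product: 2 (4S)-tridec-1-en-4-ol
Conditions: (+)-Ipc2B(allyl) (from (−)-α-pinene), Et2O, −78 °C; then NaOH, H2O2, 0 °C to rt
Reagents that add atoms: (+)-B-allyldiisopinocampheylborane, C=CCB([C@H]1C[C@H]2C[C@H](C2(C)C)[C@@H]1C)[C@H]1C[C@H]2C[C@H](C2(C)C)[C@@H]1C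
Why: Brown asymmetric allylboration through a chair transition state; the (−)-α-pinene-derived borane adds to the Re face of an aliphatic aldehyde, which sets C15 as the 4S alcohol.

Step 2
Reactants: 2 (4S)-tridec-1-en-4-ol
Product: 3 tert-butyl(dimethyl)[(4S)-tridec-1-en-4-yl]oxysilane
Conditions: TBSCl, imidazole, DMF, rt
Reagents that add atoms: tert-butyldimethylsilyl chloride, CC(C)(C)[Si](C)(C)Cl
Why: Standard silylation of a secondary alcohol; the C15 centre is not touched.

Step 3
Reactants: 3 tert-butyl(dimethyl)[(4S)-tridec-1-en-4-yl]oxysilane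
Product: 4 (3S)-3-[tert-butyl(dimethyl)silyl]oxydodecanal
Conditions: O3, CH2Cl2, −78 °C; then PPh3, −78 °C to rt
Reagents that add atoms: ozone, [O-][O+]=O
Why: Ozonolysis with reductive work-up cleaves the terminal alkene to the C13 aldehyde; the silyl ether is inert and the β-silyloxy aldehyde is used without delay to avoid elimination.

Step 4
Reactants: 4 (3S)-3-[tert-butyl(dimethyl)silyl]oxydodecanal
Product: 5 (4S,6S)-6-[tert-butyl(dimethyl)silyl]oxypentadec-1-en-4-ol
Conditions: (−)-Ipc2B(allyl) (from (+)-α-pinene), Et2O, −78 °C; then NaOH, H2O2, 0 °C to rt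
Reagents that add atoms: (−)-B-allyldiisopinocampheylborane, C=CCB([C@@H]1C[C@@H]2C[C@@H](C2(C)C)[C@H]1C)[C@@H]1C[C@@H]2C[C@@H](C2(C)C)[C@H]1C
Why: Brown allylboration under reagent control; the enantiomeric borane adds to the Si face and sets C13 anti to the C15 silyloxy group, whose own bias in the closed transition state is small.

Step 5
Reactants: 5 (4S,6S)-6-[tert-butyl(dimethyl)silyl]oxypentadec-1-en-4-ol
Product: 6 tert-butyl (4S,6S)-6-[tert-butyl(dimethyl)silyl]oxypentadec-1-en-4-yl carbonate
Conditions: Boc2O, DMAP, MeCN, rt
Reagents that add atoms: di-tert-butyl dicarbonate, CC(C)(C)OC(=O)OC(=O)OC(C)(C)C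
Why: DMAP-catalysed acylation of the C13 hydroxyl gives the tert-butyl carbonate that serves as internal oxygen nucleophile in the next step.

Step 6
Reactants: 6 tert-butyl (4S,6S)-6-[tert-butyl(dimethyl)silyl]oxypentadec-1-en-4-yl carbonate
Product: 7 (4R)-4-(iodomethyl)-6-[(2S)-2-[tert-butyl(dimethyl)silyl]oxyundecyl]-1,3-dioxan-2-one with the 4- and 6-substituents cis
Conditions: IBr, PhMe, −85 °C; then aq. Na2S2O3
Reagents that add atoms: iodine monobromide, IBr
Why: Bartlett-type iodocarbonate cyclisation: the iodonium ion is opened 6-exo by the carbonate carbonyl through a chair with both substituents equatorial and the tert-butyl group is lost, so the C11–O bond forms syn to C13.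

Step 7
Reactants: 7 (4R)-4-(iodomethyl)-6-[(2S)-2-[tert-butyl(dimethyl)silyl]oxyundecyl]-1,3-dioxan-2-one
Product: 8 (2S,4S)-4-[tert-butyl(dimethyl)silyl]oxy-1-[(2R)-oxiran-2-yl]tridecan-2-ol
Conditions: K2CO3, MeOH, rt
Reagents that add atoms: none
Why: Methanolysis of the cyclic carbonate frees both oxygens and the C11 alkoxide displaces the neighbouring primary iodide (intramolecular Williamson closure); the C11–O bond is not broken, so the syn relationship is kept and the C13 hydroxyl emerges free.

Step 8
Reactants: 8 (2S,4S)-4-[tert-butyl(dimethyl)silyl]oxy-1-[(2R)-oxiran-2-yl]tridecan-2-ol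
Product: 9 triethylsilyl ether of 8 at the C13 oxygen (epoxide C10–C11, OTES at C13, OTBS at C15)
Conditions: TESCl, imidazole, CH2Cl2, 0 °C
Reagents that add atoms: chlorotriethylsilane, CC[Si](CC)(CC)Cl
Why: Neutral silylation that leaves the epoxide intact; the triethylsilyl group marks C13 as the one oxygen to be freed later beside the two tert-butyldimethylsilyl ethers.

Step 9
Reactants: 9 triethylsilyl ether of 8; 10 ethynyltrimethylsilane
Product: 12 8-[tert-butyl(dimethyl)silyl]oxy-6-(triethylsilyl)oxy-1-(trimethylsilyl)heptadec-1-yn-4-ol (C8–C24 segment with free C11 hydroxyl), via lithium (trimethylsilyl)acetylide 11 (not isolated)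
Conditions: 10, n-BuLi, THF, −78 °C; BF3·OEt2; then 9, −78 °C
Reagents that add atoms: none
Why: Yamaguchi–Hirao alkynylation: the BF3-activated terminal epoxide is opened by the lithium acetylide at the unsubstituted carbon C10, forming C9–C10 without touching C11; the low temperature prevents silyl migration.

Step 10
Reactants: 12 C8–C24 alkynol with free C11 hydroxyl
Product: 13 4,8-bis[tert-butyl(dimethyl)silyl]oxy-6-(triethylsilyl)oxy-1-(trimethylsilyl)heptadec-1-yne
Conditions: TBSOTf, 2,6-lutidine, CH2Cl2, −78 °C
Reagents that add atoms: tert-butyldimethylsilyl triflate, CC(C)(C)[Si](C)(C)OS(=O)(=O)C(F)(F)F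
Why: Silyl triflate protection of the hindered C11 hydroxyl under buffered conditions that leave the triethylsilyl ether in place.

Step 11
Reactants: 13 C-silylated alkyne
Product: 14 4,8-bis[tert-butyl(dimethyl)silyl]oxy-6-(triethylsilyl)oxyheptadec-1-yne (terminal alkyne C8≡C9)
Conditions: K2CO3, MeOH, rt
Reagents that add atoms: none
Why: Methanolysis of the alkynyl C–Si bond is much faster than cleavage of secondary silyl ethers, which gives the terminal alkyne needed for carbometalation.

Step 12
Reactants: 14 terminal alkyne; 15 oxirane
Product: 18 (3E)-6,10-bis[tert-butyl(dimethyl)silyl]oxy-4-methyl-8-(triethylsilyl)oxynonadec-3-en-1-ol (C6–C24 segment), via (E)-alkenyldimethylalane 16 (not isolated), via lithium alkenyl(butyl)dimethylalanate 17 (not isolated)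
Conditions: Me3Al, Cp2ZrCl2, CH2Cl2, 0 °C to rt; volatiles removed; n-BuLi, hexane/THF, −78 to 0 °C; 15, 0 °C to rt; then aq. KNaC4H4O6
Reagents that add atoms: trimethylaluminium, C[Al](C)C
Why: Negishi zirconium-catalysed methylalumination adds methyl and aluminium syn with aluminium on the terminal carbon, which fixes the E-trisubstituted C8=C9 alkene; the ate complex formed with n-BuLi transfers the alkenyl group with retention to oxirane, forming C7–C8.

Step 13
Reactants: 18 C6–C24 homoallylic alcohol
Product: 19 (3E)-6,10-bis[tert-butyl(dimethyl)silyl]oxy-4-methyl-8-(triethylsilyl)oxynonadec-3-enal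
Conditions: Dess–Martin periodinane, NaHCO3, CH2Cl2, 0 °C; used crude
Reagents that add atoms: none
Why: Buffered Dess–Martin oxidation is neutral enough to give the β,γ-unsaturated aldehyde without moving C8=C9 into conjugation, provided the crude aldehyde is used at once.

Step 14
Reactants: 19 β,γ-unsaturated aldehyde
Product: 20 (5E)-8,12-bis[tert-butyl(dimethyl)silyl]oxy-6-methyl-10-(triethylsilyl)oxyhenicosa-1,5-dien-3-ol (C6 epimers)
Conditions: CH2=CHMgBr, THF, −78 °C; then aq. NH4Cl
Reagents that add atoms: vinylmagnesium bromide, C=C[Mg]Br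
Why: Grignard 1,2-addition at low temperature outruns enolisation and forms C5–C6; the new C6 centre is uncontrolled and is erased in step 20.

Step 15
Reactants: 20 allylic alcohol
Product: 21 methyl carbonate of 20 at the C6 oxygen
Conditions: ClCO2Me, pyridine, DMAP (cat.), CH2Cl2, 0 °C
Reagents that add atoms: methyl chloroformate, COC(=O)Cl
Why: Routine carbonate formation installs the leaving group for the later β-oxygen elimination; the silyl ethers are inert.

Step 16
Reactants: 21 allylic methyl carbonate with the C13 triethylsilyl ether
Product: 22 methyl (5E)-8,12-bis[tert-butyl(dimethyl)silyl]oxy-10-hydroxy-6-methylhenicosa-1,5-dien-3-yl carbonate (free C13 hydroxyl)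
Conditions: PPTS (cat.), MeOH/CH2Cl2, 0 °C
Reagents that add atoms: none
Why: Mild acid-catalysed methanolysis removes the triethylsilyl ether far faster than the bulkier tert-butyldimethylsilyl ethers and does not touch the carbonate, so C13 alone is unmasked.

Step 17
Reactants: 23 but-3-en-1-ol
Product: 24 (but-3-en-1-yloxy)(tert-butyl)dimethylsilane
Conditions: TBSCl, imidazole, CH2Cl2, rt
Reagents that add atoms: tert-butyldimethylsilyl chloride, CC(C)(C)[Si](C)(C)Cl
Why: Standard silylation of a primary alcohol.

Step 18
Reactants: 24 (but-3-en-1-yloxy)(tert-butyl)dimethylsilane; 25 acrylic acid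
Product: 26 (2E)-5-[tert-butyl(dimethyl)silyl]oxypent-2-enoic acid
Conditions: (H2IMes)(PCy3)Cl2Ru=CHPh (second-generation Grubbs catalyst, 3 mol %), CH2Cl2, 40 °C
Reagents that add atoms: none
Why: Cross-metathesis of a terminal alkene with an electron-poor acrylic partner is selective for the hetero-coupled product and strongly favours the E-enoic acid; ethene leaves.

Step 19
Reactants: 22 C13 alcohol; 26 (2E)-5-[tert-butyl(dimethyl)silyl]oxypent-2-enoic acid
Product: 28 C13 (2E)-5-[tert-butyl(dimethyl)silyl]oxypent-2-enoate of 22 (C6 methyl carbonate and terminal C4=C5 alkene), via mixed anhydride 27 (not isolated)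
Conditions: 2,4,6-Cl3C6H2COCl, Et3N, THF, rt; then 22, DMAP, PhMe, rt
Reagents that add atoms: none
Why: Yamaguchi esterification acylates the secondary C13 hydroxyl through the mixed anhydride with retention at C13; the carbonate and silyl ethers tolerate the amine bases.

Step 20
Reactants: 28 enoate ester with tethered allylic carbonate
Product: 29 (3E,6E,9E)-12-[tert-butyl(dimethyl)silyl]oxy-14-[(2S)-2-[tert-butyl(dimethyl)silyl]oxyundecyl]-4-[2-[tert-butyl(dimethyl)silyl]oxyethyl]-10-methyl-1-oxacyclotetradeca-3,6,9-trien-2-one
Conditions: [Cp*RhCl2]2 (5 mol %), AgSbF6 (20 mol %), CsOPiv (30 mol %), PivOH (1 equiv), ClCH2CH2Cl, 60 °C, slow addition of 28 to about 1 mM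
Reagents that add atoms: none
Why: Proposed new method: chloride abstraction gives a cationic Cp*Rh pivalate (trivalent rhodium) that binds the C1 ester carbonyl and cleaves the only β-C–H bond cis to it (C3–H) by concerted metalation–deprotonation, forming a five-membered alkenyl rhodacycle; the tethered terminal alkene inserts into Rh–C3 with C3 bonding to C4, and syn β-oxygen elimination of the C6 carbonate forms C5=C6 and a rhodium methyl carbonate that loses CO2 and is protonated by PivOH, so the cycle is redox-neutral and needs neither oxidant nor strong base. The closest known reaction type is the intermolecular Cp*Rh-catalysed β-C–H allylation of acrylamides with allylic carbonates, which places the allyl group cis to the carbonyl, and ester carbonyls are known to direct oxidative vinylic C–H olefination of acrylates at the same metal; neither ester direction of an allylation nor a macrocyclic version has been shown. The 14-membered ring closes by a 14-endo-trig migratory insertion in which both alkene carbons C4 and C5 become ring members. No stereocentre is created and C6 is erased, which is why both C6 epimers of 28 can be used. Site selectivity needs no outside control, because C2–H cannot reach a chelated metal and the E-enoate has a single β-hydrogen, so C4 must end cis to C1 and the arm trans, the geometry of 33. Insertion with C3 at the unsubstituted terminus C4 follows from sterics and from the carbonate oxygen holding rhodium at C5, and E geometry at C5=C6 is expected from elimination through the rotamer that keeps C4 and C7 apart. Ring closure has to beat oligomerisation, which slow addition to high dilution addresses, and the pivalate-buffered medium should leave the silyl ethers and the doubly allylic C4 and C7 methylenes alone.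

Step 21
Reactants: 29 tris-silylated macrolactone
Product: 30 (3E,6E,9E)-12-[tert-butyl(dimethyl)silyl]oxy-14-[(2S)-2-[tert-butyl(dimethyl)silyl]oxyundecyl]-4-(2-hydroxyethyl)-10-methyl-1-oxacyclotetradeca-3,6,9-trien-2-one
Conditions: HF·pyridine, pyridine, THF, 0 °C
Reagents that add atoms: none
Why: Pyridine-buffered HF·pyridine cleaves the unhindered primary silyl ether well before the two secondary ones and is too mild to open the lactone or move the alkenes.

Step 22
Reactants: 30 primary alcohol
Product: 31 2-[(3E,6E,9E)-12-[tert-butyl(dimethyl)silyl]oxy-14-[(2S)-2-[tert-butyl(dimethyl)silyl]oxyundecyl]-10-methyl-2-oxo-1-oxacyclotetradeca-3,6,9-trien-4-yl]acetaldehyde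
Conditions: Dess–Martin periodinane, NaHCO3, CH2Cl2, 0 °C; used crude
Reagents that add atoms: none
Why: Buffered Dess–Martin oxidation stops at the aldehyde under neutral conditions; the product is taken on immediately because its C1′ methylene is activated by both the aldehyde and the enoate.

Step 23
Reactants: 31 aldehyde
Product: 32 2-[(3E,6E,9E)-12-[tert-butyl(dimethyl)silyl]oxy-14-[(2S)-2-[tert-butyl(dimethyl)silyl]oxyundecyl]-10-methyl-2-oxo-1-oxacyclotetradeca-3,6,9-trien-4-yl]acetic acid
Conditions: NaClO2, NaH2PO4, 2-methylbut-2-ene, t-BuOH/H2O, 0 °C to rt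
Reagents that add atoms: sodium chlorite, [Na+].[O-]Cl=O
Why: Pinnick oxidation converts the aldehyde to the acid at mildly acidic pH without enolisation, and the alkene scavenger takes up hypochlorous acid before it can attack the ring alkenes.

Step 24
Reactants: 32 bis-silylated acid
Product: 33 2-[(3E,6E,9E,12S,14R)-12-hydroxy-14-[(2S)-2-hydroxyundecyl]-10-methyl-2-oxo-1-oxacyclotetradeca-3,6,9-trien-4-yl]acetic acid (target)
Conditions: HF·pyridine (excess), THF, 0 °C to rt
Reagents that add atoms: none
Why: Fluoride-mediated desilylation under weakly acidic conditions frees the C11 and C15 hydroxyls without base, which avoids acyl migration of the lactone and isomerisation of the glutaconate unit or skipped triene.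

## Compound list

1 | decanal | CCCCCCCCCC=O | starting material
2 | (4S)-tridec-1-en-4-ol | CCCCCCCCC[C@H](O)CC=C | intermediate
3 | tert-butyl(dimethyl)[(4S)-tridec-1-en-4-yl]oxysilane | CCCCCCCCC[C@H](O[Si](C)(C)C(C)(C)C)CC=C | intermediate
4 | (3S)-3-[tert-butyl(dimethyl)silyl]oxydodecanal | CCCCCCCCC[C@H](O[Si](C)(C)C(C)(C)C)CC=O | intermediate
5 | (4S,6S)-6-[tert-butyl(dimethyl)silyl]oxypentadec-1-en-4-ol | CCCCCCCCC[C@H](O[Si](C)(C)C(C)(C)C)C[C@@H](O)CC=C | intermediate
6 | tert-butyl (4S,6S)-6-[tert-butyl(dimethyl)silyl]oxypentadec-1-en-4-yl carbonate | CCCCCCCCC[C@H](O[Si](C)(C)C(C)(C)C)C[C@@H](OC(=O)OC(C)(C)C)CC=C | intermediate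
7 | (4R)-4-(iodomethyl)-6-[(2S)-2-[tert-butyl(dimethyl)silyl]oxyundecyl]-1,3-dioxan-2-one, 4,6-cis | CCCCCCCCC[C@H](O[Si](C)(C)C(C)(C)C)C[C@@H]1C[C@H](CI)OC(=O)O1 | intermediate
8 | (2S,4S)-4-[tert-butyl(dimethyl)silyl]oxy-1-[(2R)-oxiran-2-yl]tridecan-2-ol | CCCCCCCCC[C@H](O[Si](C)(C)C(C)(C)C)C[C@@H](O)C[C@@H]1CO1 | intermediate
9 | C13 triethylsilyl ether of 8 | CCCCCCCCC[C@H](O[Si](C)(C)C(C)(C)C)C[C@@H](O[Si](CC)(CC)CC)C[C@@H]1CO1 | intermediate
10 | ethynyltrimethylsilane | C[Si](C)(C)C#C | starting material
11 | lithium (trimethylsilyl)acetylide | C[Si](C)(C)C#C[Li] | intermediate (not isolated)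
12 | 8-[tert-butyl(dimethyl)silyl]oxy-6-(triethylsilyl)oxy-1-(trimethylsilyl)heptadec-1-yn-4-ol | CCCCCCCCC[C@H](O[Si](C)(C)C(C)(C)C)C[C@@H](O[Si](CC)(CC)CC)C[C@@H](O)CC#C[Si](C)(C)C | intermediate
13 | 4,8-bis[tert-butyl(dimethyl)silyl]oxy-6-(triethylsilyl)oxy-1-(trimethylsilyl)heptadec-1-yne | CCCCCCCCC[C@H](O[Si](C)(C)C(C)(C)C)C[C@@H](O[Si](CC)(CC)CC)C[C@@H](O[Si](C)(C)C(C)(C)C)CC#C[Si](C)(C)C | intermediate
14 | 4,8-bis[tert-butyl(dimethyl)silyl]oxy-6-(triethylsilyl)oxyheptadec-1-yne | CCCCCCCCC[C@H](O[Si](C)(C)C(C)(C)C)C[C@@H](O[Si](CC)(CC)CC)C[C@@H](O[Si](C)(C)C(C)(C)C)CC#C | intermediate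
15 | oxirane | C1CO1 | starting material
16 | (E)-alkenyldimethylalane from 14 (Al on C8, methyl on C9) | CCCCCCCCC[C@H](O[Si](C)(C)C(C)(C)C)C[C@@H](O[Si](CC)(CC)CC)C[C@@H](O[Si](C)(C)C(C)(C)C)C/C(C)=C/[Al](C)C | intermediate (not isolated)
17 | lithium alkenyl(butyl)dimethylalanate | [Li+].CCCCCCCCC[C@H](O[Si](C)(C)C(C)(C)C)C[C@@H](O[Si](CC)(CC)CC)C[C@@H](O[Si](C)(C)C(C)(C)C)C/C(C)=C/[Al-](C)(C)CCCC | intermediate (not isolated)
18 | (3E)-6,10-bis[tert-butyl(dimethyl)silyl]oxy-4-methyl-8-(triethylsilyl)oxynonadec-3-en-1-ol | CCCCCCCCC[C@H](O[Si](C)(C)C(C)(C)C)C[C@@H](O[Si](CC)(CC)CC)C[C@@H](O[Si](C)(C)C(C)(C)C)C/C(C)=C/CCO | intermediate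
19 | (3E)-6,10-bis[tert-butyl(dimethyl)silyl]oxy-4-methyl-8-(triethylsilyl)oxynonadec-3-enal | CCCCCCCCC[C@H](O[Si](C)(C)C(C)(C)C)C[C@@H](O[Si](CC)(CC)CC)C[C@@H](O[Si](C)(C)C(C)(C)C)C/C(C)=C/CC=O | intermediate
20 | (5E)-8,12-bis[tert-butyl(dimethyl)silyl]oxy-6-methyl-10-(triethylsilyl)oxyhenicosa-1,5-dien-3-ol (C6 epimers, one drawn) | CCCCCCCCC[C@H](O[Si](C)(C)C(C)(C)C)C[C@@H](O[Si](CC)(CC)CC)C[C@@H](O[Si](C)(C)C(C)(C)C)C/C(C)=C/C[C@H](O)C=C | intermediate
21 | methyl carbonate of 20 | CCCCCCCCC[C@H](O[Si](C)(C)C(C)(C)C)C[C@@H](O[Si](CC)(CC)CC)C[C@@H](O[Si](C)(C)C(C)(C)C)C/C(C)=C/C[C@H](OC(=O)OC)C=C | intermediate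
22 | methyl (5E)-8,12-bis[tert-butyl(dimethyl)silyl]oxy-10-hydroxy-6-methylhenicosa-1,5-dien-3-yl carbonate | CCCCCCCCC[C@H](O[Si](C)(C)C(C)(C)C)C[C@@H](O)C[C@@H](O[Si](C)(C)C(C)(C)C)C/C(C)=C/C[C@H](OC(=O)OC)C=C | intermediate
23 | but-3-en-1-ol | C=CCCO | starting material
24 | (but-3-en-1-yloxy)(tert-butyl)dimethylsilane | C=CCCO[Si](C)(C)C(C)(C)C | intermediate
25 | acrylic acid | C=CC(=O)O | starting material
26 | (2E)-5-[tert-butyl(dimethyl)silyl]oxypent-2-enoic acid | CC(C)(C)[Si](C)(C)OCC/C=C/C(=O)O | intermediate
27 | mixed anhydride of 26 with 2,4,6-trichlorobenzoic acid | CC(C)(C)[Si](C)(C)OCC/C=C/C(=O)OC(=O)c1c(Cl)cc(Cl)cc1Cl | intermediate (not isolated)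
28 | C13 (2E)-5-[tert-butyl(dimethyl)silyl]oxypent-2-enoate of 22 | CCCCCCCCC[C@H](O[Si](C)(C)C(C)(C)C)C[C@@H](OC(=O)/C=C/CCO[Si](C)(C)C(C)(C)C)C[C@@H](O[Si](C)(C)C(C)(C)C)C/C(C)=C/C[C@H](OC(=O)OC)C=C | intermediate
29 | (3E,6E,9E)-12-[tert-butyl(dimethyl)silyl]oxy-14-[(2S)-2-[tert-butyl(dimethyl)silyl]oxyundecyl]-4-[2-[tert-butyl(dimethyl)silyl]oxyethyl]-10-methyl-1-oxacyclotetradeca-3,6,9-trien-2-one | CCCCCCCCC[C@H](O[Si](C)(C)C(C)(C)C)C[C@@H]1C[C@@H](O[Si](C)(C)C(C)(C)C)C/C(C)=C/C/C=C/C/C(CCO[Si](C)(C)C(C)(C)C)=C\C(=O)O1 | intermediate
30 | 4-(2-hydroxyethyl) analogue of 29 | CCCCCCCCC[C@H](O[Si](C)(C)C(C)(C)C)C[C@@H]1C[C@@H](O[Si](C)(C)C(C)(C)C)C/C(C)=C/C/C=C/C/C(CCO)=C\C(=O)O1 | intermediate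
31 | arm aldehyde (2-oxoethyl at C3) | CCCCCCCCC[C@H](O[Si](C)(C)C(C)(C)C)C[C@@H]1C[C@@H](O[Si](C)(C)C(C)(C)C)C/C(C)=C/C/C=C/C/C(CC=O)=C\C(=O)O1 | intermediate
32 | bis-silylated acid | CCCCCCCCC[C@H](O[Si](C)(C)C(C)(C)C)C[C@@H]1C[C@@H](O[Si](C)(C)C(C)(C)C)C/C(C)=C/C/C=C/C/C(CC(=O)O)=C\C(=O)O1 | intermediate
33 | 2-[(3E,6E,9E,12S,14R)-12-hydroxy-14-[(2S)-2-hydroxyundecyl]-10-methyl-2-oxo-1-oxacyclotetradeca-3,6,9-trien-4-yl]acetic acid | CCCCCCCCC[C@H](O)C[C@@H]1C[C@@H](O)C/C(C)=C/C/C=C/C/C(CC(=O)O)=C\C(=O)O1 | target

## Step count and least certain steps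

Total: 24 steps. Longest linear sequence: 22 steps (steps 1–16 and 19–24); steps 17 and 18 form the two-step side branch to acid 26.

**Step 20 (key step; the only step beyond known chemistry).** The ester may bind the cationic rhodium too weakly for C–H cleavage, or the carbonate and alkenes may tie the catalyst up. Intermolecular allylation could outrun ring closure, β-hydride elimination could compete with β-oxygen elimination, the C5=C6 alkene could form with Z geometry, or the new skipped dienoate could slide into conjugation. The fallback uses known reactions and sets out from alcohol 22.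
- Commercial tert-butyl(but-3-yn-1-yloxy)dimethylsilane is deprotonated with n-BuLi and acylated with ClCO2Me to give methyl 5-[tert-butyl(dimethyl)silyl]oxypent-2-ynoate F1.
- Stannylcupration under equilibrating conditions ((Me3Sn)(PhS)CuLi, THF, −48 °C, then MeOH) gives methyl (2Z)-5-[tert-butyl(dimethyl)silyl]oxy-3-(trimethylstannyl)pent-2-enoate F2, with tin cis to the ester.
- Stille coupling of F2 with the allylic carbonate of 22 (Pd2(dba)3, zerovalent palladium, AsPh3, LiCl, NMP, 40 °C) goes through the π-allyl complex, attacks at the unsubstituted terminus C4 and keeps the alkenyl geometry, giving the open-chain hydroxy methyl ester F3.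
- Me3SnOH in ClCH2CH2Cl hydrolyses the methyl ester without base to the seco acid F4.
- Macrolactonisation with 2-methyl-6-nitrobenzoic anhydride and DMAP at high dilution closes the ring at O13–C1, and the route is rejoined at 29.

**Step 12.** Carbometalation may be slow or incomplete next to the two bulky silyloxy groups, and the alanate may transfer butyl or methyl instead of the alkenyl group to oxirane. The fallback sets out from 14: the same methylalumination is run and alane 16 is quenched with I2 to give the (E)-alkenyl iodide F5; iodine–lithium exchange (t-BuLi, Et2O, −78 °C) followed by oxirane 15 and BF3·OEt2 gives 18, where the route is rejoined.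

**Step 13 (with step 14).** The β,γ-unsaturated aldehyde 19 may lose its C8=C9 position by migration into conjugation on handling, or be enolised by the Grignard reagent instead of undergoing addition. The fallback avoids any aldehyde and sets out from 14 through the alkenyl iodide F5 described above.
- After iodine–lithium exchange and transmetalation (MgBr2·OEt2, catalytic CuBr·SMe2), the alkenyl metal opens racemic epichlorohydrin at its unsubstituted epoxide carbon to give the chlorohydrin F6.
- K2CO3 in MeOH closes it to the terminal epoxide F7.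
- Excess dimethylsulfonium methylide (trimethylsulfonium iodide, n-BuLi, THF, −10 °C to rt) converts the terminal epoxide into the one-carbon-longer allylic alcohol, which is 20, where the route is rejoined.

**Step 19.** Activation of acid 26 in the presence of DMAP may lead, through a vinylketene, to loss of conjugation or of E geometry in the enoate, which would remove the one β-hydrogen the key step needs. The fallback sets out from 22: acylation with diethylphosphonoacetic acid (EDC·HCl, catalytic DMAP) gives the C13 diethylphosphonoacetate F8, and a Horner–Wadsworth–Emmons reaction under Masamune–Roush conditions (LiCl, i-Pr2NEt, MeCN) with commercial 3-[tert-butyl(dimethyl)silyl]oxypropanal builds the E-enoate in place, rejoining the route at 28.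

**Step 22 (with step 23).** Aldehyde 31 may tautomerise through its dienol, moving the C2=C3 double bond toward the aldehyde or scrambling its geometry before the second oxidation. The fallback sets out from 29: excess HF·pyridine removes all three silyl groups to give the triol lactone F9, and catalytic TEMPO with PhI(OAc)2 in MeCN/pH 7 buffer oxidises only the primary alcohol through to the acid, the aldehyde hydrate being consumed as it forms. This returns to the route at 33.

## Further compounds

F1 | step 20 | methyl 5-[tert-butyl(dimethyl)silyl]oxypent-2-ynoate | COC(=O)C#CCCO[Si](C)(C)C(C)(C)C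
F2 | step 20 | methyl (2Z)-5-[tert-butyl(dimethyl)silyl]oxy-3-(trimethylstannyl)pent-2-enoate | COC(=O)/C=C(/CCO[Si](C)(C)C(C)(C)C)[Sn](C)(C)C
F3 | step 20 | open-chain hydroxy methyl ester (C1 methyl ester, free C13 hydroxyl) | CCCCCCCCC[C@H](O[Si](C)(C)C(C)(C)C)C[C@@H](O)C[C@@H](O[Si](C)(C)C(C)(C)C)C/C(C)=C/C/C=C/C/C(CCO[Si](C)(C)C(C)(C)C)=C\C(=O)OC
F4 | step 20 | seco acid (C1 acid, free C13 hydroxyl) | CCCCCCCCC[C@H](O[Si](C)(C)C(C)(C)C)C[C@@H](O)C[C@@H](O[Si](C)(C)C(C)(C)C)C/C(C)=C/C/C=C/C/C(CCO[Si](C)(C)C(C)(C)C)=C\C(=O)O
F5 | step 12 | (E)-alkenyl iodide (iodine on C8, methyl on C9) | CCCCCCCCC[C@H](O[Si](C)(C)C(C)(C)C)C[C@@H](O[Si](CC)(CC)CC)C[C@@H](O[Si](C)(C)C(C)(C)C)C/C(C)=C/I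
F6 | step 13 | chlorohydrin (C6 hydroxyl, C5 chloride; C6 epimers) | CCCCCCCCC[C@H](O[Si](C)(C)C(C)(C)C)C[C@@H](O[Si](CC)(CC)CC)C[C@@H](O[Si](C)(C)C(C)(C)C)C/C(C)=C/CC(O)CCl
F7 | step 13 | terminal epoxide at C5–C6 (C6 epimers) | CCCCCCCCC[C@H](O[Si](C)(C)C(C)(C)C)C[C@@H](O[Si](CC)(CC)CC)C[C@@H](O[Si](C)(C)C(C)(C)C)C/C(C)=C/CC1CO1
F8 | step 19 | C13 diethylphosphonoacetate of 22 | CCCCCCCCC[C@H](O[Si](C)(C)C(C)(C)C)C[C@@H](OC(=O)CP(=O)(OCC)OCC)C[C@@H](O[Si](C)(C)C(C)(C)C)C/C(C)=C/C[C@H](OC(=O)OC)C=C
F9 | step 22 | triol lactone (free C11, C15 and arm hydroxyls) | CCCCCCCCC[C@H](O)C[C@@H]1C[C@@H](O)C/C(C)=C/C/C=C/C/C(CCO)=C\C(=O)O1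
A1 | alternative 1 | chloroacetaldehyde | ClCC=O
A2 | alternative 1 | acetaldehyde | CC=O
A3 | alternative 1 | (3R,5S)-6-chloro-3,5-dihydroxyhexanal | ClC[C@@H](O)C[C@@H](O)CC=O
A4 | alternative 2 | open-chain C1 enal / C15 ketone with free C11 and C13 hydroxyls | CCCCCCCCCC(=O)C[C@@H](O)C[C@@H](O)C/C(C)=C/C/C=C/C/C(CCO[Si](C)(C)C(C)(C)C)=C\C=O
A5 | alternative 2 | samarium diiodide | I[Sm]I
A6 | alternative 2 | 14-membered lactone with free C11 and C15 hydroxyls and silyloxyethyl arm | CCCCCCCCC[C@H](O)C[C@@H]1C[C@@H](O)C/C(C)=C/C/C=C/C/C(CCO[Si](C)(C)C(C)(C)C)=C\C(=O)O1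
A7 | alternative 3 | diyne ester with two methyl-capped alkynes | CCCCCCCCC[C@H](O[Si](C)(C)C(C)(C)C)C[C@@H](OC(=O)/C=C(CCO[Si](C)(C)C(C)(C)C)\CC#CC)C[C@@H](O[Si](C)(C)C(C)(C)C)C/C(C)=C/CC#CC
A8 | alternative 3 | Mo(≡C–C6H4-4-OMe)(OSiPh3)3 | COc1ccc(cc1)C#[Mo](O[Si](c1ccccc1)(c1ccccc1)c1ccccc1)(O[Si](c1ccccc1)(c1ccccc1)c1ccccc1)O[Si](c1ccccc1)(c1ccccc1)c1ccccc1
A9 | alternative 3 | 14-membered cycloalkyne lactone with C5–C6 triple bond | CCCCCCCCC[C@H](O[Si](C)(C)C(C)(C)C)C[C@@H]1C[C@@H](O[Si](C)(C)C(C)(C)C)C/C(C)=C/CC#CC/C(CCO[Si](C)(C)C(C)(C)C)=C\C(=O)O1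
A10 | alternative 3 | but-2-yne | CC#CC
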